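## Retrosynthetic overview
1. Target ⇒ its bis-silyl ether ⇒ (Stille, C6–prenyl bond) a (3S)-6-bromoisoflavanone. The prenyl group is sensitive to the iodane, so it enters only after the oxidative step.
2. (3S)-6-Bromoisoflavanone ⇒ 2'-hydroxychalcone, in one flask. A chiral aryl-λ3-iodane drives the Cβ→Cα 1,2-aryl shift (isoflavone-synthase logic, sets C3). The 2'-OH closes O1–C2 to a 2-methoxyisoflavanone, the O-methyl form of the biosynthetic 2-hydroxyisoflavanone. Et3SiH then takes C2 to CH2, so no isoflavone is formed.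
3. Chalcone ⇒ Claisen–Schmidt condensation of a bromoresacetophenone with a hydroxydimethoxybenzaldehyde.
4. Ring order: rings A and B are bought. Ring C is the only ring formed (step 3).

Assumption 1: compounds 1, 2 and 7 are catalogue items, and the C2-symmetric iodane of step 3 (drawn without its configuration), COC(=O)C(C)Oc1cccc(OC(C)C(=O)OC)c1I(OC(C)=O)OC(C)=O, is used as a known reagent (2-iodoresorcinol + enantiopure methyl lactate by Mitsunobu reaction, then NaBO3·4H2O/AcOH) and its iodoarene is recovered.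
Assumption 2: both enantiomers of the iodane are available, one from each enantiomer of methyl lactate; the iodane that gives (3S) is identified in the first run and the route is written for it.

## Route

Step 1
Reactants: 1 1-(5-bromo-2,4-dihydroxyphenyl)ethan-1-one; 2 4-hydroxy-2,5-dimethoxybenzaldehyde
Product: 3 (E)-1-(5-bromo-2,4-dihydroxyphenyl)-3-(4-hydroxy-2,5-dimethoxyphenyl)prop-2-en-1-one
Conditions: dry HCl (sat.), EtOAc/EtOH 4:1, 0 °C to rt, 24 h
Reagents that add atoms: none
Why: In this acid-catalysed Claisen–Schmidt (crossed aldol) condensation the enol of 1 adds to the protonated, non-enolisable aldehyde 2 and dehydration through the well-stabilised benzylic cation gives only the E-enone, so none of the three phenols needs masking, whereas in base the aldehyde phenoxide would be unreactive.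

Step 2
Reactants: 3 the trihydroxychalcone
Product: 4 (E)-1-{5-bromo-4-[(tert-butyldimethylsilyl)oxy]-2-hydroxyphenyl}-3-{4-[(tert-butyldimethylsilyl)oxy]-2,5-dimethoxyphenyl}prop-2-en-1-one
Conditions: TBSCl (2.2 equiv), imidazole (4.5 equiv), DMF, 0 °C to rt, 3 h
Reagents that add atoms: tert-butyldimethylsilyl chloride, CC(C)(C)[Si](C)(C)Cl
Why: This selective O-silylation caps the two free, oxidisable phenols, while the 2'-OH is held in a hydrogen bond to the ketone, stays unreactive and remains free for the ring closure.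

Step 3
Reactants: 4 the bis-TBS 2'-hydroxychalcone
Product: 6 (3S)-6-bromo-7-[(tert-butyldimethylsilyl)oxy]-3-{4-[(tert-butyldimethylsilyl)oxy]-2,5-dimethoxyphenyl}chroman-4-one, via 2-methoxyisoflavanone 5 (not isolated)
Conditions: ArI(OAc)2 (1.1 equiv, the enantiomer that delivers 3S, Ar = 2,6-bis[1-(methoxycarbonyl)ethoxy]phenyl), BF3·OEt2 (2 equiv), MeOH (3 equiv), CH2Cl2, −78 to −40 °C, 3 h; then −78 °C, Et3SiH (10 equiv), BF3·OEt2 (3 equiv), −78 to −45 °C; pH 7 buffer at −45 °C
Reagents that add atoms: methanol, CO (supplies the 2-OMe group of 5, which is lost again on the way to 6)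
Why: Proposed new method: the BF3-activated lactate-derived aryl-λ3-iodane binds one face of the enone C=C at Cα while methanol caps the benzylic Cβ, the very electron-rich ring B then shifts from Cβ to Cα anti to the departing iodoarene (stereospecific inversion at Cα, which fixes C3 as S), the chelated 2'-OH closes ring C on the resulting C2 oxocarbenium ion to give 5, and re-ionisation of 5 at −78 °C under a tenfold excess of Et3SiH lets hydride capture at C2 outrun loss of H-3, so the stereocentre survives instead of being erased in an isoflavone; the closest known reaction types are the enantioselective trivalent-iodine oxidative 1,2-aryl migration of chalcones to α-aryl-β,β-dimethoxy ketones, the acid cyclisation of such acetals of 2'-hydroxychalcones, and the Et3SiH/BF3·OEt2 ionic reduction of cyclic acetals.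

Step 4
Reactants: 6 the (3S)-6-bromoisoflavanone bis-TBS ether; 7 tributyl(3-methylbut-2-en-1-yl)stannane
Product: 8 (3S)-7-[(tert-butyldimethylsilyl)oxy]-3-{4-[(tert-butyldimethylsilyl)oxy]-2,5-dimethoxyphenyl}-6-(3-methylbut-2-en-1-yl)chroman-4-one
Conditions: Pd(PPh3)4 (8 mol %), degassed toluene, 95 °C, 10 h
Reagents that add atoms: none
Why: In this Stille cross-coupling, zerovalent palladium inserts into C6–Br, prenyl passes from tin to palladium and reductive elimination at the unsubstituted allyl terminus gives the linear prenyl arene, while the base-free, non-polar medium leaves the acidic C3–H untouched.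

Step 5
Reactants: 8 the prenylated bis-TBS isoflavanone
Product: 9 (3S)-7-hydroxy-3-(4-hydroxy-2,5-dimethoxyphenyl)-6-(3-methylbut-2-en-1-yl)chroman-4-one (CNP0256988.2)
Conditions: Et3N·3HF (6 equiv), THF, 0 °C to rt, 4 h
Reagents that add atoms: none
Why: In this fluoride-mediated desilylation the strong Si–F bond drives cleavage of both aryl silyl ethers, and the weakly acidic HF–amine complex neither enolises C3 (no racemisation) nor protonates the prenyl alkene (no chroman formation).

## Compound list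
1 | 1-(5-bromo-2,4-dihydroxyphenyl)ethan-1-one | CC(=O)c1cc(Br)c(O)cc1O | starting material
2 | 4-hydroxy-2,5-dimethoxybenzaldehyde | COc1cc(C=O)c(OC)cc1O | starting material
3 | (E)-1-(5-bromo-2,4-dihydroxyphenyl)-3-(4-hydroxy-2,5-dimethoxyphenyl)prop-2-en-1-one | COc1cc(/C=C/C(=O)c2cc(Br)c(O)cc2O)c(OC)cc1O | intermediate
4 | bis-TBS ether of 3 (4'-O and 4-O silylated, 2'-OH free) | COc1cc(/C=C/C(=O)c2cc(Br)c(O[Si](C)(C)C(C)(C)C)cc2O)c(OC)cc1O[Si](C)(C)C(C)(C)C | intermediate
5 | (3S)-6-bromo-2-methoxy-7-(TBSO)-3-[4-(TBSO)-2,5-dimethoxyphenyl]chroman-4-one, both C2 epimers, not isolated | COc1cc([C@H]2C(OC)Oc3cc(O[Si](C)(C)C(C)(C)C)c(Br)cc3C2=O)c(OC)cc1O[Si](C)(C)C(C)(C)C | intermediate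
6 | (3S)-6-bromo-7-(TBSO)-3-[4-(TBSO)-2,5-dimethoxyphenyl]chroman-4-one | COc1cc([C@H]2COc3cc(O[Si](C)(C)C(C)(C)C)c(Br)cc3C2=O)c(OC)cc1O[Si](C)(C)C(C)(C)C | intermediate
7 | tributyl(3-methylbut-2-en-1-yl)stannane | CCCC[Sn](CCCC)(CCCC)CC=C(C)C | starting material
8 | (3S)-7-(TBSO)-3-[4-(TBSO)-2,5-dimethoxyphenyl]-6-(3-methylbut-2-en-1-yl)chroman-4-one | COc1cc([C@H]2COc3cc(O[Si](C)(C)C(C)(C)C)c(CC=C(C)C)cc3C2=O)c(OC)cc1O[Si](C)(C)C(C)(C)C | intermediate
9 | (3S)-7-hydroxy-3-(4-hydroxy-2,5-dimethoxyphenyl)-6-(3-methylbut-2-en-1-yl)chroman-4-one | COc1cc([C@H]2COc3cc(O)c(CC=C(C)C)cc3C2=O)c(OC)cc1O | target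

## Step count and risks
Total step count: 5. Longest linear sequence: 5 (steps 1 to 5). The enantiomeric excess is checked by chiral HPLC after steps 3, 4 and 5.

**Step 3 (highest risk).** Four things can go wrong:
- The C2 oxocarbenium ion may lose H-3 to give the isoflavone.
- An acyclic methoxycarbenium ion may be reduced to a methyl ether before ring C closes.
- Ring B may be oxidised by electron transfer.
- The level of induction on this heavily oxygenated chalcone is unknown.

The fallback sets out from 4 and comes back at 6. It sets the stereocentre by reduction instead of by the aryl shift.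
- 4 is treated with achiral PhI(OAc)2, BF3·OEt2 and MeOH in CH2Cl2 without silane. This gives the racemic acetal 6-bromo-2-methoxy-7-(TBSO)-3-[4-(TBSO)-2,5-dimethoxyphenyl]chroman-4-one F1.
- On warming to rt, F1 loses methanol to give the isoflavone 6-bromo-7-(TBSO)-3-[4-(TBSO)-2,5-dimethoxyphenyl]-4H-chromen-4-one F2.
- Asymmetric transfer hydrogenation with RuCl[(S,S)-TsDPEN](p-cymene) in HCO2H/Et3N first saturates C2=C3. This gives the rapidly racemising isoflavanone rac-6-bromo-7-(TBSO)-3-[4-(TBSO)-2,5-dimethoxyphenyl]chroman-4-one F3.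
- Under dynamic kinetic resolution the same catalyst then reduces the ketone of F3 to the cis alcohol (3S,4S)-6-bromo-7-(TBSO)-3-[4-(TBSO)-2,5-dimethoxyphenyl]chroman-4-ol F4.
- Dess–Martin periodinane in CH2Cl2 at 0 °C re-oxidises C4 without touching C3 and gives 6.
- Any isoflavone formed as a by-product of step 3 can be fed into this sequence.

**Step 4.** Ten hours at 95 °C may erode the labile C3 centre. The hindered, electron-rich bromide may couple slowly, and some branched 1,1-dimethylallyl product may form.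

The fallback sets out from 1 and comes back at 8. It carries a less reactive alkene through the oxidation and builds the prenyl group by metathesis under neutral conditions.
- Stille allylation of 1 (allyltributylstannane, Pd(PPh3)4, DMF, 90 °C, no stereocentre present yet) gives 1-(5-allyl-2,4-dihydroxyphenyl)ethan-1-one F5.
- The conditions of steps 1 to 3 are then repeated on F5.
- This gives the chalcone (E)-1-(5-allyl-2,4-dihydroxyphenyl)-3-(4-hydroxy-2,5-dimethoxyphenyl)prop-2-en-1-one F6.
- Silylation gives its bis-TBS ether (E)-1-[5-allyl-4-(TBSO)-2-hydroxyphenyl]-3-[4-(TBSO)-2,5-dimethoxyphenyl]prop-2-en-1-one F7.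
- The iodane step passes through the non-isolated acetal (3S)-6-allyl-2-methoxy-7-(TBSO)-3-[4-(TBSO)-2,5-dimethoxyphenyl]chroman-4-one F8.
- Silane reduction gives (3S)-6-allyl-7-(TBSO)-3-[4-(TBSO)-2,5-dimethoxyphenyl]chroman-4-one F9.
- The monosubstituted allyl alkene is far less nucleophilic than the donor-substituted enone C=C. It should therefore outlast 1.05 equiv of iodane, which a prenyl group would not.
- Cross-metathesis of F9 with 2-methyl-2-butene (second-generation Hoveyda–Grubbs catalyst, CH2Cl2, 35 °C) gives 8.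

**Step 1.** The electron-rich hydroxyaldehyde may condense sluggishly, and some flavanone may form in strong acid.

The fallback sets out from 1 and 2 and comes back at 3. It masks the phenols and condenses in base.
- MOMCl/i-Pr2NEt converts 1 into 1-[5-bromo-2-hydroxy-4-(methoxymethoxy)phenyl]ethan-1-one F10.
- The same conditions convert 2 into 2,5-dimethoxy-4-(methoxymethoxy)benzaldehyde F11.
- KOH in EtOH at rt joins them to (E)-1-[5-bromo-2-hydroxy-4-(methoxymethoxy)phenyl]-3-[2,5-dimethoxy-4-(methoxymethoxy)phenyl]prop-2-en-1-one F12.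
- HCl in MeOH at 40 °C removes both MOM groups to give 3.

## Further compounds
F1 | step 3 | rac-6-bromo-2-methoxy-7-(TBSO)-3-[4-(TBSO)-2,5-dimethoxyphenyl]chroman-4-one | COc1cc(C2C(OC)Oc3cc(O[Si](C)(C)C(C)(C)C)c(Br)cc3C2=O)c(OC)cc1O[Si](C)(C)C(C)(C)C
F2 | step 3 | 6-bromo-7-(TBSO)-3-[4-(TBSO)-2,5-dimethoxyphenyl]-4H-chromen-4-one | COc1cc(-c2coc3cc(O[Si](C)(C)C(C)(C)C)c(Br)cc3c2=O)c(OC)cc1O[Si](C)(C)C(C)(C)C
F3 | step 3 | rac-6-bromo-7-(TBSO)-3-[4-(TBSO)-2,5-dimethoxyphenyl]chroman-4-one | COc1cc(C2COc3cc(O[Si](C)(C)C(C)(C)C)c(Br)cc3C2=O)c(OC)cc1O[Si](C)(C)C(C)(C)C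
F4 | step 3 | (3S,4S)-6-bromo-7-(TBSO)-3-[4-(TBSO)-2,5-dimethoxyphenyl]chroman-4-ol (cis) | COc1cc([C@H]2COc3cc(O[Si](C)(C)C(C)(C)C)c(Br)cc3[C@H]2O)c(OC)cc1O[Si](C)(C)C(C)(C)C
F5 | step 4 | 1-(5-allyl-2,4-dihydroxyphenyl)ethan-1-one | CC(=O)c1cc(CC=C)c(O)cc1O
F6 | step 4 | (E)-1-(5-allyl-2,4-dihydroxyphenyl)-3-(4-hydroxy-2,5-dimethoxyphenyl)prop-2-en-1-one | COc1cc(/C=C/C(=O)c2cc(CC=C)c(O)cc2O)c(OC)cc1O
F7 | step 4 | (E)-1-[5-allyl-4-(TBSO)-2-hydroxyphenyl]-3-[4-(TBSO)-2,5-dimethoxyphenyl]prop-2-en-1-one | COc1cc(/C=C/C(=O)c2cc(CC=C)c(O[Si](C)(C)C(C)(C)C)cc2O)c(OC)cc1O[Si](C)(C)C(C)(C)C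
F8 | step 4 | (3S)-6-allyl-2-methoxy-7-(TBSO)-3-[4-(TBSO)-2,5-dimethoxyphenyl]chroman-4-one, both C2 epimers | COc1cc([C@H]2C(OC)Oc3cc(O[Si](C)(C)C(C)(C)C)c(CC=C)cc3C2=O)c(OC)cc1O[Si](C)(C)C(C)(C)C
F9 | step 4 | (3S)-6-allyl-7-(TBSO)-3-[4-(TBSO)-2,5-dimethoxyphenyl]chroman-4-one | COc1cc([C@H]2COc3cc(O[Si](C)(C)C(C)(C)C)c(CC=C)cc3C2=O)c(OC)cc1O[Si](C)(C)C(C)(C)C
F10 | step 1 | 1-[5-bromo-2-hydroxy-4-(methoxymethoxy)phenyl]ethan-1-one | CC(=O)c1cc(Br)c(OCOC)cc1O
F11 | step 1 | 2,5-dimethoxy-4-(methoxymethoxy)benzaldehyde | COCOc1cc(OC)c(C=O)cc1OC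
F12 | step 1 | (E)-1-[5-bromo-2-hydroxy-4-(methoxymethoxy)phenyl]-3-[2,5-dimethoxy-4-(methoxymethoxy)phenyl]prop-2-en-1-one | COCOc1cc(OC)c(/C=C/C(=O)c2cc(Br)c(OCOC)cc2O)cc1OC
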